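**Plan** (isochromanone numbering; side chain C1′–C11′)
1. Retrosynthesis: the O–CH3 bond at C8 is cut last. Then the side-chain bond C4′–C5′ is cut (C5′ is β to the C7′ ketone, so it is the terminal carbon of hept-1-en-3-one) while a bond absent from the target, C1–C4′, is added, which turns lactone carbon C1 into the hemiketal carbon of a bridged bicycle.
2. Enabling feature: C1 is an acyl carbon bonded to ring oxygen O2 and aryl carbon C8a of the dimethoxybenzene ring. An oxygen radical on the C1 hemiketal can break only C1–C4′, which creates the lactone C=O of the six-membered ring and releases the C4′ radical.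
3. Further cuts: C8a–C1 (aryllithium onto an ε-lactone), aryl C–Br, O2–C1 (Baeyer–Villiger insertion), C3–C4 (benzylation of cyclohexanone). Cyclohexanone supplies C1, C3 and C1′–C4′.
4. Forward ring order: cyclohexanone → oxepan-2-one → bridged isochroman hemiketal (six-membered O-ring closed) → fragmentation of the bicycle with chain joining → release of the 8-OH.
5. Stereochemistry: C3 (R) comes from RAMP-hydrazone benzylation and is carried with retention through the Baeyer–Villiger shift; it is not enolisable afterwards.

Key step: step 6

Assumption: hept-1-en-3-one (butyl vinyl ketone) is taken as a purchasable reagent and distilled before use.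

**Step 1**
Reactants: 1 cyclohexanone; 2 RAMP, (R)-1-amino-2-(methoxymethyl)pyrrolidine
Product: 3 cyclohexanone RAMP hydrazone
Conditions: neat, 60 °C (or PhH, reflux, Dean–Stark)
Reagents that add atoms: none
Why: Condensation of the ketone with the Enders hydrazine auxiliary should give the hydrazone cleanly; no stereocentre is formed yet.

**Step 2**
Reactants: 3 cyclohexanone RAMP hydrazone; 4 3,5-dimethoxybenzyl bromide
Product: 7 (R)-2-(3,5-dimethoxybenzyl)cyclohexan-1-one, via lithium azaenolate 5 (not isolated), via alkylated hydrazone 6 (not isolated)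
Conditions: LDA, THF, 0 °C; 4, −100 °C → rt; then sat. aq. oxalic acid, Et2O, rt
Reagents that add atoms: water, SMILES O
Why: Enders SAMP/RAMP hydrazone alkylation, in which the chelated azaenolate is benzylated on the face left open by the methoxymethylpyrrolidine (with RAMP this should give the R ketone, the mirror image of the SAMP outcome), followed by two-phase oxalic acid hydrolysis that should release the α-chiral ketone without racemisation.

**Step 3**
Reactants: 7 (R)-2-(3,5-dimethoxybenzyl)cyclohexan-1-one
Product: 8 (7R)-7-(3,5-dimethoxybenzyl)oxepan-2-one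
Conditions: mCPBA, NaHCO3, CH2Cl2, 0 °C → rt
Reagents that add atoms: 3-chloroperoxybenzoic acid (mCPBA), SMILES OOC(=O)c1cccc(Cl)c1
Why: Baeyer–Villiger oxidation, in which the more substituted α-carbon migrates with retention of configuration, so that oxygen is inserted between the carbonyl carbon and the stereocentre, which now carries the future lactone oxygen O2.

**Step 4**
Reactants: 8 (7R)-7-(3,5-dimethoxybenzyl)oxepan-2-one
Product: 9 (7R)-7-(2-bromo-3,5-dimethoxybenzyl)oxepan-2-one
Conditions: NBS, MeCN, 0 °C, dark
Reagents that add atoms: N-bromosuccinimide (NBS), SMILES O=C1CCC(=O)N1Br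
Why: Electrophilic aromatic bromination of a 5-alkylresorcinol dimethyl ether should go para to one methoxy group and ortho to the alkyl group (the two such positions are equivalent), which is the carbon that becomes C8a.

**Step 5**
Reactants: 9 (7R)-7-(2-bromo-3,5-dimethoxybenzyl)oxepan-2-one
Product: 12 (1S,3R)-6,8-dimethoxy-1,3-butanoisochroman-1-ol (bridged hemiketal), via aryllithium 10 (not isolated), via lithium hemiketalate 11 (not isolated)
Conditions: t-BuLi (2 equiv), THF, −100 → −78 °C; then pH 7 buffer
Reagents that add atoms: none
Why: Parham-type cyclisation, in which bromine–lithium exchange at −100 °C should outrun attack on the lactone and the aryllithium adds 6-exo to the lactone carbonyl held 1,3 to the benzylic arm across the ring oxygen, giving after protonation the bridged hemiketal whose C1 configuration is dictated by the tetramethylene bridge from C3.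

**Step 6**
Reactants: 12 (1S,3R)-6,8-dimethoxy-1,3-butanoisochroman-1-ol; 13 hept-1-en-3-one
Product: 17 (3R)-6,8-dimethoxy-3-(7-oxoundecyl)isochroman-1-one, via alkoxy radical 14 (not isolated), via primary alkyl radical 15 (not isolated), via α-keto radical 16 (not isolated)
Conditions: [Ir(dF(CF3)ppy)2(5,5′-d(CF3)bpy)]PF6 (2 mol %), 2,4,6-collidine (2 equiv), 13 (4 equiv), CH2Cl2, 450 nm LEDs, rt, degassed
Reagents that add atoms: none
Why: Proposed new method: the photoexcited Ir(III) complex oxidises the 2,4-dimethoxyaryl ring that sits on C1 while collidine takes the hemiketal proton (proton-coupled electron transfer), which gives alkoxy radical 14; β-scission of C1–C4′, the only β-bond whose cleavage does not expel an aryl or an oxygen radical, forms the aryl-conjugated lactone C=O and primary radical 15, which adds to the terminal carbon of enone 13 (C4′–C5′ bond), and α-keto radical 16 is reduced by Ir(II) and protonated by collidinium, so that the step is redox-neutral and atom-economic. The closest known reaction types are the photocatalytic PCET ring opening of 1-arylcycloalkanols to aryl ketones with release of an alkyl radical, the alkoxy-radical fragmentation of bicyclic hemiketals to lactones, and Giese additions of radicals released by alkoxy β-scission. No ring is closed: the seven-membered oxygen ring and the nine-membered carbocycle of the bicycle are opened, and the six-membered ring survives as the dihydroisocoumarin lactone. No stereocentre is created; C1 becomes trigonal and C3 (R) is a spectator. The step needs O–H activation at C1 alone and trapping of 15 before it is lost, which the substrate secures through the electron-rich arene bonded directly to the carbinol carbon (the site of oxidation) and through the polarity match of the nucleophilic primary radical with the enone used in excess, which should be faster than 1,5-hydrogen transfer from C3–H.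

**Step 7**
Reactants: 17 (3R)-6,8-dimethoxy-3-(7-oxoundecyl)isochroman-1-one
Product: 19 (3R)-8-hydroxy-6-methoxy-3-(7-oxoundecyl)isochroman-1-one (target), via aryloxydichloroborane 18 (not isolated)
Conditions: BCl3 (2.5 equiv), CH2Cl2, −78 → 0 °C; then H2O
Reagents that add atoms: none
Why: Chelation-directed Lewis acid demethylation, in which BCl3 bound to the lactone carbonyl should cleave only the peri 8-methoxy group and leave the 6-methoxy group, the ketone and C3 unchanged.

**Compound list**
1 | cyclohexanone | O=C1CCCCC1 | starting material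
2 | RAMP, (R)-1-amino-2-(methoxymethyl)pyrrolidine | COC[C@H]1CCCN1N | starting material
3 | cyclohexanone RAMP hydrazone | COC[C@H]1CCCN1N=C1CCCCC1 | intermediate
4 | 3,5-dimethoxybenzyl bromide | COc1cc(CBr)cc(OC)c1 | starting material
5 | lithium azaenolate of 3 | [Li]N(N1CCC[C@@H]1COC)C1=CCCCC1 | intermediate (not isolated)
6 | RAMP hydrazone of (R)-2-(3,5-dimethoxybenzyl)cyclohexanone | COC[C@H]1CCCN1N=C1CCCC[C@@H]1Cc1cc(OC)cc(OC)c1 | intermediate (not isolated)
7 | (R)-2-(3,5-dimethoxybenzyl)cyclohexan-1-one | O=C1CCCC[C@@H]1Cc1cc(OC)cc(OC)c1 | intermediate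
8 | (7R)-7-(3,5-dimethoxybenzyl)oxepan-2-one | O=C1CCCC[C@H](Cc2cc(OC)cc(OC)c2)O1 | intermediate
9 | (7R)-7-(2-bromo-3,5-dimethoxybenzyl)oxepan-2-one | O=C1CCCC[C@H](Cc2cc(OC)cc(OC)c2Br)O1 | intermediate
10 | aryllithium from 9 | O=C1CCCC[C@H](Cc2cc(OC)cc(OC)c2[Li])O1 | intermediate (not isolated)
11 | lithium alkoxide of hemiketal 12 | COc1cc2C[C@H]3CCCC[C@](O[Li])(O3)c2c(OC)c1 | intermediate (not isolated)
12 | (1S,3R)-6,8-dimethoxy-1,3-butanoisochroman-1-ol (C1 bears OH, O2, C8a and C4′; C1′–C4′ bridge from C3 to C1) | COc1cc2C[C@H]3CCCC[C@](O)(O3)c2c(OC)c1 | intermediate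
13 | hept-1-en-3-one | C=CC(=O)CCCC | starting material
14 | C1 alkoxy radical of 12 | COc1cc2C[C@H]3CCCC[C@]([O])(O3)c2c(OC)c1 | intermediate (not isolated)
15 | 4-[(3R)-6,8-dimethoxy-1-oxoisochroman-3-yl]butyl radical | [CH2]CCC[C@@H]1Cc2cc(OC)cc(OC)c2C(=O)O1 | intermediate (not isolated)
16 | α-keto radical adduct of 15 and 13 | CCCCC(=O)[CH]CCCCC[C@@H]1Cc2cc(OC)cc(OC)c2C(=O)O1 | intermediate (not isolated)
17 | (3R)-6,8-dimethoxy-3-(7-oxoundecyl)isochroman-1-one | CCCCC(=O)CCCCCC[C@@H]1Cc2cc(OC)cc(OC)c2C(=O)O1 | intermediate
18 | 8-O-dichloroboryl derivative of the target | CCCCC(=O)CCCCCC[C@@H]1Cc2cc(OC)cc(OB(Cl)Cl)c2C(=O)O1 | intermediate (not isolated)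
19 | (3R)-8-hydroxy-6-methoxy-3-(7-oxoundecyl)isochroman-1-one | CCCCC(=O)CCCCCC[C@@H]1Cc2cc(OC)cc(O)c2C(=O)O1 | target

**Step count:** 7 steps in total; longest linear sequence 7 steps (1 → 3 → 7 → 8 → 9 → 12 → 17 → 19).

**Steps most likely to fail**

Step 6. Several processes may divert it: ring–chain tautomerism of the hemiketal followed by oxidation at the C3 oxygen and loss of the benzyl group by β-scission, back electron transfer without O–H cleavage, deprotonation of the oxidised arene at the benzylic C4–H, or oligomerisation of the vinyl ketone. The fallback sets out from 12 and uses known chemistry. Oxidative alkoxy-radical fragmentation with Pb(OAc)4 and Cu(OAc)2 (pyridine, benzene, 80 °C), in which the C4′ radical is oxidised by copper(II) to the alkene, should give (3R)-3-(but-3-en-1-yl)-6,8-dimethoxyisochroman-1-one F1. Anti-Markovnikov hydroboration with catecholborane (cat. N,N-dimethylacetamide, CH2Cl2) should give the B-alkylcatecholborane F2. This is treated in the same flask with 13, DMPU, water and air in an oxygen-initiated radical chain conjugate addition, and the route is rejoined at 17.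

Step 5. The alkyllithium may add to the lactone carbonyl, or the aryllithium may enolise the lactone, in place of ring closure. The fallback sets out from 9 and gives up the bicycle. Hydrolysis (LiOH, THF/H2O, careful acidification) should give (6R)-7-(2-bromo-3,5-dimethoxyphenyl)-6-hydroxyheptanoic acid F3. Palladium-catalysed carbonylative lactonisation (Pd(OAc)2, Xantphos, CO 1 atm, Et3N, toluene, 100 °C) should give 5-[(3R)-6,8-dimethoxy-1-oxoisochroman-3-yl]pentanoic acid F4. Esterification with N-hydroxyphthalimide (DIC, DMAP, CH2Cl2) should give the N-acyloxyphthalimide of this acid F5. Decarboxylative Giese addition to 13 (Ni(ClO4)2·6H2O, Zn, LiCl, MeCN; or Ru(bpy)3Cl2, Hantzsch ester, blue LEDs) rejoins the route at 17.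

Step 2. Facial selectivity in the azaenolate benzylation may be incomplete, or the α-stereocentre may epimerise during hydrazone cleavage. The fallback sets out from 1 and replaces the auxiliary by catalysis. Aldol condensation of 1 (in excess) with commercial 3,5-dimethoxybenzaldehyde (NaOH, EtOH/H2O) should give (E)-2-(3,5-dimethoxybenzylidene)cyclohexan-1-one F6. Iridium-catalysed asymmetric hydrogenation of the exocyclic enone (Ir–phosphine-oxazoline complex of the enantiomer that delivers the R ketone, H2, CH2Cl2) rejoins the route at 7.

**Further compounds**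
F1 | step 6 | (3R)-3-(but-3-en-1-yl)-6,8-dimethoxyisochroman-1-one | C=CCC[C@@H]1Cc2cc(OC)cc(OC)c2C(=O)O1
F2 | step 6 | 2-{4-[(3R)-6,8-dimethoxy-1-oxoisochroman-3-yl]butyl}-1,3,2-benzodioxaborole | B1(CCCC[C@@H]2Cc3cc(OC)cc(OC)c3C(=O)O2)Oc2ccccc2O1
F3 | step 5 | (6R)-7-(2-bromo-3,5-dimethoxyphenyl)-6-hydroxyheptanoic acid | OC(=O)CCCC[C@@H](O)Cc1cc(OC)cc(OC)c1Br
F4 | step 5 | 5-[(3R)-6,8-dimethoxy-1-oxoisochroman-3-yl]pentanoic acid | OC(=O)CCCC[C@@H]1Cc2cc(OC)cc(OC)c2C(=O)O1
F5 | step 5 | 1,3-dioxoisoindolin-2-yl 5-[(3R)-6,8-dimethoxy-1-oxoisochroman-3-yl]pentanoate | O=C(CCCC[C@@H]1Cc2cc(OC)cc(OC)c2C(=O)O1)ON1C(=O)c2ccccc2C1=O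
F6 | step 2 | (E)-2-(3,5-dimethoxybenzylidene)cyclohexan-1-one | O=C1CCCC/C1=C\c1cc(OC)cc(OC)c1
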